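## Structural features

The target is a C19 gibberellin-type acid. A cyclohexane (ring A: C1–C5, C10), a cyclopentane (ring B: C5, C6, C8, C9, C10) and a bicyclo[3.2.1]octane (rings C and D: C8, C9, C11–C16) are fused in a row, and a γ-lactone (C19, O) bridges C4 and C10 across ring A. There are nine stereocentres. C4, C8 and C10 are quaternary carbons linked through C5 and C9, C16 is a tertiary carbinol, and the contiguous array C3–C4–C5–C6 lies next to the lactone. Ring B is cis-fused to the six-membered ring C (H9 on the face of the C15–C16 bridge, C10 axial on ring C). The 3-hydroxyl is axial and anti to C19, and the 16-hydroxyl points endo, toward C11 and C12. The β-hydroxy lactone is the fragile unit: base opens C3–C4 by retro-aldol and recloses it to the equatorial 3-epimer. The tertiary 16-alcohol can ionise and rearrange in strong acid, and the C7 carboxyl is hindered. The real difficulty is the dense set C4, C5, C10, C9, C8 together with the axial C3 alcohol, not the C/D bicycle itself. The key step exploits that C8, C9, C11–C14 with C10 on C9 and C15–C17 on C13 are the ten carbons of the p-menthane skeleton of (R)-limonene and (R)-perillaldehyde. C13 is its only stereocentre and is 1,3 to C8 across C14, so one C8–C15 bond closes ring D and creates quaternary C8.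

## Logic of the disconnections

**31 ⇒ 30 ⇒ 29 (no skeletal bond).** The acid is released last from a benzyl ester, and ring A is saturated just before. The β-hydroxy lactone tolerates neither hydroxide nor hot acid, and the allylic C10–O bond of 29 would be hydrogenolysed on palladium, so diimide comes first and hydrogenolysis second. The gain is two neutral closing steps. The demand is that nothing else reducible remains, so C16 must already carry its methyl and hydroxyl.

**29 ⇒ 28 (C1=C2).** Ring A is opened at the alkene made by ring-closing metathesis. This allows C3–C4 to be made intermolecularly in the step before. The gain is that ring A comes from two vinyl groups. The demand is that the vinyl on C10 and the hydroxyallyl on C4 are cis on the lactone ring and that no other reactive alkene is present.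

**28 ⇒ 24 + 25 (C5–C6 and C3–C4).** C5 is β to C19 and C6 is α to C7, so C5–C6 is a Michael bond. The lactone enolate born in that addition is the only regiospecific C4 nucleophile, and it is intercepted by 25. C3 is deliberately kept outside the ring at this point. A ring-forming aldol onto a tethered aldehyde is forced, when chelated, to the equatorial alcohol, which is also where retro-aldol equilibration ends. The gain is ring B and four stereocentres. The demand is that 24 has no acidic C–H other than that on C6.

**24 ⇒ 22 + 23 (C4–C19 and C19–O).** The butenolide is cut to a (Z)-iodoalkenyl carbinol and 23. The gain is that C19 arrives at the lactone oxidation level in one step. The demand is that iodine and C10 are cis on C4=C5.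

**22 ⇒ 20 + 21 (C10–C1), and 20 ⇒ 19 (no skeletal bond).** Quaternary C10 is made by addition to a ketone next to C9. The C5 unit is placed on the ketone and C1 comes as the nucleophile, because the Felkin–Anh sense then gives the required C10. C9 can be corrected only while C10 is a carbonyl and is frozen from 22 onward, so C9 must be right before this step. 20 comes from 19 by adding HI across the alkyne.

**19 ⇒ 18 ⇒ 14 + 15 + 16 (C10–C5 and C16–C17), and 14 ⇒ 13 (C16=C17).** The methylene left by the key step is traded for a ketone. Methyl must enter from the open exo face, whereas hydration of the alkene would put oxygen on that face instead. The gain is that both carbonyls of 14 are used in one operation. The demand is that the aldehyde reacts before the ketone.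

**13 ⇒ 11 (C8–C15, the key disconnection).** Cutting this bond opens ring D and returns a monocyclic enal with one stereocentre. The gain is one ring, one skeletal bond and two stereocentres. The demand is conjugate rather than carbonyl attack and a controlled protonation at C9.

**11 ⇒ 9 + 10, and 9 ⇒ 8 (C–Si, then C–Cl).** The allylsilane is drawn from the isopropenyl group by ene chlorination and silylation. The demand is that the enal survives both.

**8 ⇒ 7 ⇒ 4 + 5 (C6–C8).** The arm is placed on C8 by 1,2-addition to a C8 ketone. The enal is then created by oxidative 1,3-transposition of the tertiary allylic alcohol, which can only put the double bond between C8 and C9. A conjugate addition to the β-carbon of an existing enal followed by re-oxidation would have no such regiocontrol. The demand is 1,2- and not 1,4-addition to 4.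

**4 ⇒ 3 ⇒ 2 ⇒ 1 (functional group changes only).** The ring alkene of 1 becomes the epoxide, then the exocyclic allylic alcohol, then the enone. C13 is never touched.

## Other disconnections considered

**Alternative 1:** The cut is C9–C11 of ring C. In the forward sense an amino-acid-catalysed intramolecular aldol condensation (Hajos–Parrish reaction) converts the prochiral triketone A1 into the bicyclic enedione A2. The methyl ketone carbon C11 attacks one of two enantiotopic ring carbonyls and water is lost.
- In favour: quaternary C8 is made catalytically from achiral, cheap material. The propargyl group is C15–C17, waiting for a bond from C13 to C16. Hydrogenation of the enone of A2 should add hydrogen cis to the angular group, which is the B/C relationship of the target. On this point the alternative is better than the chosen plan, whose C9 rests on a kinetic protonation in step 8.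
- Against: the induction of this aldol is best for an angular methyl and is expected to fall for propargyl, whereas in the chosen plan C13 is bought enantiopure and C8 follows without a selectivity question. The oxygen pattern of A2 is misplaced: C6 is a ketone carbon that must still gain C7, and the C12 oxygen must be removed after ring D is closed. C10, C5, C4, C3, ring A and the lactone are not addressed.
- Comparison: both key steps are robust closures onto a carbonyl-activated carbon (enamine aldol against Lewis-acid allylation). The alternative starts shorter but pays in redox and homologation steps, so it is judged no shorter than the 18 steps chosen.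

**Alternative 2:** The cut is C4–C5. In the forward sense the δ-lactone A3, whose ring oxygen sits on allylic C1 next to a C10=C5 alkene, is turned by an amide base and a silyl chloride into its silyl ketene acetal. This undergoes Ireland–Claisen rearrangement through the boat transition state that the lactone ring enforces. Ring A closes by ring contraction and the acid A4 with a free C19 carboxyl and a C1=C10 alkene results.
- In favour: quaternary C4 and adjacent C5 are set in one suprafacial pericyclic event with chirality transfer from C1. The C19 acid and C1=C10 alkene of A4 are placed for a later lactonisation that would set C10 intramolecularly. On the fidelity of C4, C5 and C10 this alternative is better than the chosen plan, where C10 depends on Felkin–Anh control in step 13.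
- Against: it solves ring A only and presupposes the whole B/C/D tricycle with the C5=C10 alkene, a defined C1 carbinol and the C3 oxygen. The enolate of A3 has a β-oxygen at C3 and can eliminate unless that oxygen is held as an alkoxide. The later lactonisation of A4 must protonate C1 and attack C10 without moving the alkene. C7 is at the alcohol level and must be re-oxidised.
- Comparison: it builds ring A on a finished core, whereas the chosen plan grows rings B and A outward from the C/D bicycle. It is expected to be the longest of the four.

**Alternative 3:** The cuts are C5–C6 and C3–C4 together. In the forward sense an amine or carbonate base deprotonates the malonate of A5. C6 adds to C5 of the butenolide, and the lactone enolate at C4 closes onto the tethered C3 aldehyde to give the pentacyclic diester A6.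
- In favour: two rings and the centres C5, C4 and C3 arise in one mild step. C5 and C4 are dictated by the cis lactone fusion and the tether, and the lactone enolate needs no strong base. The chosen plan uses the same logic for C5–C6 (step 15), so on C5 and C4 the two are equal. For the A/B stage the alternative is better in step count (one step against steps 15 to 17).
- Against: the ring-forming aldol, when the metal bridges the two oxygens, leads to the equatorial C3 alcohol, and under equilibrating base retro-aldol drains toward the same epimer; the target has the axial one. The second ester on C6 must later be removed under conditions the β-hydroxy lactone may not tolerate. The disconnection does not say how the C/D bicycle, C9 and C10 are obtained; A5 would need the same chemistry as 24.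
- Comparison: the chosen plan keeps the Michael half and replaces the aldol half by an intermolecular aldol and metathesis to reach the axial C3 alcohol.

Key step: step 8

Assumption: atom numbers are gibberellane numbers, and C7 is carried as a benzyl ester from step 4 to step 18 (a protecting-group change that leaves the skeletons of 11 and 13 as required), because saponifying a C7 methyl ester at the end would expose the β-hydroxy lactone to retro-aldol epimerisation at C3.

## Route

Step 1
Reactants: 1 (R)-(+)-limonene
Product: 2 (4R)-1,2-epoxy-p-menth-8-ene (limonene 1,2-oxide; both epoxide diastereomers)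
Conditions: mCPBA (1.0 equiv), CH2Cl2, 0 °C
Reagents that add atoms: mCPBA (3-chloroperoxybenzoic acid), OOC(=O)c1cccc(Cl)c1
Why: Prilezhaev epoxidation; the trisubstituted ring alkene is more electron-rich than the 1,1-disubstituted isopropenyl group and reacts first. The epoxide configuration is irrelevant because C8 and C9 become trigonal in steps 3 to 5, and C13 is not touched.

Step 2
Reactants: 2 (4R)-1,2-epoxy-p-menth-8-ene
Product: 3 (5R)-2-methylidene-5-(prop-1-en-2-yl)cyclohexan-1-ol (both C1 epimers)
Conditions: lithium diisopropylamide, Et2O, 0 °C to rt; then H2O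
Reagents that add atoms: none
Why: Base-promoted isomerisation of an epoxide to an allylic alcohol (syn β-elimination); the amide removes a proton of the C10 methyl group, the least hindered β-hydrogen in both epoxide diastereomers, so oxygen stays on C8 and the C9=C10 methylene appears.

Step 3
Reactants: 3 (5R)-2-methylidene-5-(prop-1-en-2-yl)cyclohexan-1-ol
Product: 4 (5R)-2-methylidene-5-(prop-1-en-2-yl)cyclohexan-1-one
Conditions: Dess–Martin periodinane, CH2Cl2, 0 °C; solution used at once
Reagents that add atoms: none
Why: Dess–Martin oxidation of a secondary allylic alcohol under conditions too mild to move the exocyclic alkene into the ring. The α-methylene ketone is kept cold and dilute because such enones dimerise.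

Step 4
Reactants: 4 (5R)-2-methylidene-5-(prop-1-en-2-yl)cyclohexan-1-one; 5 benzyl acetate
Product: 7 benzyl 2-[(5R)-1-hydroxy-2-methylidene-5-(prop-1-en-2-yl)cyclohexyl]acetate (both C1 epimers), via lithium ester enolate 6 (not isolated)
Conditions: lithium diisopropylamide, THF, −78 °C; then 4, −78 °C; then H2O
Reagents that add atoms: none
Why: Kinetic aldol-type 1,2-addition of a lithium ester enolate to an enone carbonyl at −78 °C (conjugate addition needs equilibration at higher temperature); this forms C6–C8. The new carbinol centre at C8 is lost in step 5.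

Step 5
Reactants: 7 benzyl 2-[(5R)-1-hydroxy-2-methylidene-5-(prop-1-en-2-yl)cyclohexyl]acetate
Product: 8 benzyl 2-[(5R)-2-formyl-5-(prop-1-en-2-yl)cyclohex-1-en-1-yl]acetate
Conditions: pyridinium chlorochromate, 4 Å molecular sieves, CH2Cl2, rt
Reagents that add atoms: pyridinium chlorochromate, [O-][Cr](=O)(=O)Cl.c1cc[nH+]cc1
Why: Babler–Dauben oxidative transposition; the chromate ester of the tertiary allylic alcohol shifts by a [3,3] process to the primary allylic chromate on C10, which is oxidised to the aldehyde. The double bond can only end between C8 and C9, so the arm sits on the β-carbon of the enal without a regiochemical choice.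

Step 6
Reactants: 8 benzyl 2-[(5R)-2-formyl-5-(prop-1-en-2-yl)cyclohex-1-en-1-yl]acetate
Product: 9 benzyl 2-[(5R)-5-(3-chloroprop-1-en-2-yl)-2-formylcyclohex-1-en-1-yl]acetate
Conditions: Ca(OCl)2, CO2 (solid), CH2Cl2/H2O, 0 °C
Reagents that add atoms: calcium hypochlorite, [Ca+2].[O-]Cl.[O-]Cl
Why: Ene-type allylic chlorination by hypochlorous acid; chlorine adds to the terminal carbon of the isopropenyl group and a methyl proton is lost, giving the transposed allyl chloride. The tetrasubstituted enal alkene is electron-poor and does not react.

Step 7
Reactants: 9 benzyl 2-[(5R)-5-(3-chloroprop-1-en-2-yl)-2-formylcyclohex-1-en-1-yl]acetate; 10 hexamethyldisilane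
Product: 11 benzyl 2-[(5R)-2-formyl-5-[3-(trimethylsilyl)prop-1-en-2-yl]cyclohex-1-en-1-yl]acetate
Conditions: Pd(PPh3)4 (5 mol %), THF, 80 °C
Reagents that add atoms: none
Why: Palladium-catalysed silylation of an allylic chloride with a disilane (oxidative addition to zerovalent palladium, Si–Si cleavage by the π-allyl chloride complex, reductive elimination). The two CH2 termini of the π-allyl unit are equivalent, so no regioisomer can form.

Step 8
Reactants: 11 benzyl 2-[(5R)-2-formyl-5-[3-(trimethylsilyl)prop-1-en-2-yl]cyclohex-1-en-1-yl]acetate
Product: 13 benzyl 2-[(1S,2R,5R)-2-formyl-6-methylidenebicyclo[3.2.1]octan-1-yl]acetate, via aluminium enolate 12 (not isolated)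
Conditions: EtAlCl2 (1.2 equiv), CH2Cl2, −78 °C; then H2O/THF, −78 °C
Reagents that add atoms: none
Why: Intramolecular Hosomi–Sakurai conjugate allylation: EtAlCl2 binds the aldehyde oxygen, the terminal CH2 of the allylsilane (future C15) adds to the β-carbon C8, the β-silyl cation at C16 loses silicon to chloride to leave the C16=C17 methylene, and the aluminium enolate 12 is protonated at C9 on quenching. The closest known reaction type is the Lewis-acid-mediated intramolecular addition of 2-substituted allylsilanes to enones and enals that gives bridged bicycles with a new quaternary carbon. Ring D closes 5-exo-trig with respect to the enal (C9 stays outside the new ring), while both carbons of the allylsilane π bond become ring members, so the side chain must twist for overlap. C8 is fixed by the tether: the side chain sits on C13, which is 1,3 to C8, and can reach C8 only when pseudoaxial and only on its own face, so the (R) centre C13 is relayed to the quaternary centre without a choice. C9 is set in the quench: it is an exocyclic enolate carbon of ring C, the proton should arrive along the less hindered equatorial line (away from the syn-axial hydrogens on C12 and C14), and the formyl group is left axial, cis to the C6 arm. The step needs conjugate rather than carbonyl attack; the two-atom reach from C13 spans C8 but not the formyl carbon on the para position, and EtAlCl2 also scavenges protons that would protodesilylate 11. The benzyl ester is a spectator.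

Step 9
Reactants: 13 benzyl 2-[(1S,2R,5R)-2-formyl-6-methylidenebicyclo[3.2.1]octan-1-yl]acetate
Product: 14 benzyl 2-[(1S,2R,5R)-2-formyl-6-oxobicyclo[3.2.1]octan-1-yl]acetate
Conditions: O3, CH2Cl2, −78 °C; then Me2S
Reagents that add atoms: ozone, [O-][O+]=O
Why: Ozonolysis of the only alkene; C17 leaves as formaldehyde and C16 becomes the ketone needed for methyl addition. The neutral reductive work-up leaves the aldehyde and C9 alone.

Step 10
Reactants: 14 benzyl 2-[(1S,2R,5R)-2-formyl-6-oxobicyclo[3.2.1]octan-1-yl]acetate; 15 prop-1-yn-1-ylmagnesium bromide; 16 methylmagnesium bromide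
Product: 18 benzyl 2-[(1S,2R,5R,6S)-6-hydroxy-2-(1-hydroxybut-2-yn-1-yl)-6-methylbicyclo[3.2.1]octan-1-yl]acetate (both epimers at the propargylic carbinol), via keto alkoxide 17 (not isolated)
Conditions: 15 (1.05 equiv), THF, −78 °C; then 16 (2.5 equiv), −78 to −40 °C; then H2O
Reagents that add atoms: none
Why: Two Grignard additions in order of carbonyl reactivity: the alkynyl reagent takes the aldehyde at −78 °C (C10–C5 bond; carbinol configuration irrelevant), then the methyl reagent adds to the C16 ketone. Methyl should enter from the exo face, on the side of the one-carbon bridge C14 and away from the axial hydrogen on C11, giving the endo hydroxyl (16S). The benzyl ester should not be attacked below −40 °C.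

Step 11
Reactants: 18 benzyl 2-[(1S,2R,5R,6S)-6-hydroxy-2-(1-hydroxybut-2-yn-1-yl)-6-methylbicyclo[3.2.1]octan-1-yl]acetate
Product: 19 benzyl 2-[(1S,2R,5R,6S)-2-(but-2-ynoyl)-6-hydroxy-6-methylbicyclo[3.2.1]octan-1-yl]acetate
Conditions: Dess–Martin periodinane, CH2Cl2, 0 °C
Reagents that add atoms: none
Why: Dess–Martin oxidation of the secondary propargylic alcohol; the tertiary alcohol cannot react. The medium is not basic and C9–H, next to quaternary C8, is slow to enolise, so C9 is kept.

Step 12
Reactants: 19 benzyl 2-[(1S,2R,5R,6S)-2-(but-2-ynoyl)-6-hydroxy-6-methylbicyclo[3.2.1]octan-1-yl]acetate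
Product: 20 benzyl 2-[(1S,2R,5R,6S)-6-hydroxy-2-[(2Z)-3-iodobut-2-enoyl]-6-methylbicyclo[3.2.1]octan-1-yl]acetate
Conditions: NaI, AcOH, rt
Reagents that add atoms: sodium iodide, [Na+].[I-]
Why: Conjugate hydroiodination of an ynone; iodide adds to the β-carbon C4 and protonation occurs anti, giving the (Z)-β-iodo enone with iodine and C10 on the same side of C4=C5, as the later lactonisation needs.

Step 13
Reactants: 20 benzyl 2-[(1S,2R,5R,6S)-6-hydroxy-2-[(2Z)-3-iodobut-2-enoyl]-6-methylbicyclo[3.2.1]octan-1-yl]acetate; 21 ethenylmagnesium bromide
Product: 22 benzyl 2-[(1S,2R,5R,6S)-6-hydroxy-2-[(3R,4Z)-3-hydroxy-5-iodohexa-1,4-dien-3-yl]-6-methylbicyclo[3.2.1]octan-1-yl]acetate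
Conditions: 21 (3 equiv), THF, −78 °C; then H2O
Reagents that add atoms: none
Why: Felkin–Anh 1,2-addition of a Grignard reagent: the vinyl group should approach the ketone anti to the C9–C8 bond (quaternary C8 is the large group), passing the C9 hydrogen, with the carbonyl oxygen flanked by C11. This places O, vinyl (C1) and the iodoalkenyl group (C5) around C10 as in the target. One equivalent of 21 is spent on the C16 hydroxyl, and at −78 °C carbonyl addition should outrun iodide displacement and attack on the ester.

Step 14
Reactants: 22 benzyl 2-[(1S,2R,5R,6S)-6-hydroxy-2-[(3R,4Z)-3-hydroxy-5-iodohexa-1,4-dien-3-yl]-6-methylbicyclo[3.2.1]octan-1-yl]acetate; 23 carbon monoxide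
Product: 24 benzyl 2-[(1S,2R,5R,6S)-2-[(2S)-2-ethenyl-4-methyl-5-oxo-2,5-dihydrofuran-2-yl]-6-hydroxy-6-methylbicyclo[3.2.1]octan-1-yl]acetate
Conditions: PdCl2(PPh3)2 (5 mol %), CO (1 atm), Et3N, THF, 50 °C
Reagents that add atoms: none
Why: Palladium-catalysed carbonylative lactonisation of a (Z)-γ-iodo allylic alcohol (oxidative addition, CO insertion, capture of the acyl palladium by the tertiary hydroxyl); this closes the butenolide and brings in C19. C10 is not affected; its descriptor changes only because the ranking of its substituents changes.

Step 15
Reactants: 24 benzyl 2-[(1S,2R,5R,6S)-2-[(2S)-2-ethenyl-4-methyl-5-oxo-2,5-dihydrofuran-2-yl]-6-hydroxy-6-methylbicyclo[3.2.1]octan-1-yl]acetate; 25 acrolein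
Product: 28 tetracyclic hydroxy lactone benzyl ester (rings B, C, D plus the 19,10-lactone; vinyl on C10; (1S)-1-hydroxyprop-2-en-1-yl on C4; 3S,4S,5R,6S,8R,9R,10R,13R,16S), via dilithium ester enolate 26 (not isolated), via lithium lactone enolate 27 (not isolated)
Conditions: lithium diisopropylamide (2.2 equiv), THF, −78 °C; then 25, −78 °C; then H2O
Reagents that add atoms: none
Why: Tandem intramolecular Michael addition and intermolecular aldol reaction: the ester enolate at C6 closes ring B 5-exo onto C5 of the butenolide on the face of C9 (only the cis-fused bicycle is strain-free, so C5 follows C10), with the ester group on the convex face (C6; also the stable epimer, trans to C4). The lactone enolate 27, which could not be made by deprotonation next to an aldehyde, adds to acrolein on its convex face, anti to C6 and syn to the C10 vinyl group (C4). A Zimmerman–Traxler chair with the vinyl group equatorial places O3 and the C18 methyl syn, which corresponds to the axial 3-hydroxyl of the target (C3); carbonyl addition of lithium enolates to acrolein is the normal course at −78 °C.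

Step 16
Reactants: 28 tetracyclic hydroxy lactone benzyl ester
Product: 29 benzyl ester of the 1,2-didehydro target (pentacyclic; C1=C2; 3S,4S,5R,6S,8R,9R,10R,13R,16S)
Conditions: second-generation Grubbs catalyst RuCl2(=CHPh)(PCy3)(H2IMes) (5 mol %), CH2Cl2, 40 °C
Reagents that add atoms: none
Why: Ring-closing metathesis between the vinyl group on C10 and the vinyl group on C3 forms C1=C2 and the six-membered ring A bridged by the lactone. Both groups are on the same face of the lactone ring as a consequence of step 15; free hydroxyls are tolerated and there is no other alkene.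

Step 17
Reactants: 29 benzyl ester of the 1,2-didehydro target
Product: 30 benzyl ester of the target (3S,4S,5R,6S,8R,9R,10R,13R,16S)
Conditions: 2-nitrobenzenesulfonohydrazide, Et3N, CH2Cl2, rt
Reagents that add atoms: none
Why: Diimide reduction (syn transfer of H2 to the cis-disubstituted alkene). Unlike hydrogenation on palladium it cannot hydrogenolyse the allylic C10–O lactone bond or the allylic C3–O bond; no stereocentre is made.

Step 18
Reactants: 30 benzyl ester of the target
Product: 31 target acid CNP0343121.3
Conditions: H2 (1 atm), Pd/C, EtOAc, rt
Reagents that add atoms: none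
Why: Hydrogenolysis of the benzyl ester under neutral conditions releases the C7 acid. With ring A saturated no allylic C–O bond is left, and neither the β-hydroxy lactone nor the tertiary alcohol sees acid or base.

## Compound list

1 | (R)-(+)-limonene | CC1=CC[C@@H](CC1)C(C)=C | starting material
2 | (4R)-1,2-epoxy-p-menth-8-ene (both epoxide diastereomers) | CC12OC1C[C@@H](CC2)C(C)=C | intermediate
3 | (5R)-2-methylidene-5-(prop-1-en-2-yl)cyclohexan-1-ol (both C1 epimers) | C=C1CC[C@@H](C(C)=C)CC1O | intermediate
4 | (5R)-2-methylidene-5-(prop-1-en-2-yl)cyclohexan-1-one | C=C1CC[C@@H](C(C)=C)CC1=O | intermediate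
5 | benzyl acetate | CC(=O)OCc1ccccc1 | starting material
6 | lithium enolate of benzyl acetate (not isolated) | C=C(O[Li])OCc1ccccc1 | intermediate
7 | benzyl 2-[(5R)-1-hydroxy-2-methylidene-5-(prop-1-en-2-yl)cyclohexyl]acetate (both C1 epimers) | C=C1CC[C@@H](C(C)=C)CC1(O)CC(=O)OCc1ccccc1 | intermediate
8 | benzyl 2-[(5R)-2-formyl-5-(prop-1-en-2-yl)cyclohex-1-en-1-yl]acetate | O=CC1=C(CC(=O)OCc2ccccc2)C[C@H](C(C)=C)CC1 | intermediate
9 | benzyl 2-[(5R)-5-(3-chloroprop-1-en-2-yl)-2-formylcyclohex-1-en-1-yl]acetate | O=CC1=C(CC(=O)OCc2ccccc2)C[C@H](C(=C)CCl)CC1 | intermediate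
10 | hexamethyldisilane | C[Si](C)(C)[Si](C)(C)C | starting material
11 | benzyl 2-[(5R)-2-formyl-5-[3-(trimethylsilyl)prop-1-en-2-yl]cyclohex-1-en-1-yl]acetate (key-step precursor) | O=CC1=C(CC(=O)OCc2ccccc2)C[C@H](C(=C)C[Si](C)(C)C)CC1 | intermediate
12 | chloro(ethyl)aluminium enolate of 13 (not isolated) | CC[Al](Cl)OC=C1CC[C@@H]2C[C@]1(CC2=C)CC(=O)OCc1ccccc1 | intermediate
13 | benzyl 2-[(1S,2R,5R)-2-formyl-6-methylidenebicyclo[3.2.1]octan-1-yl]acetate (key-step product) | O=C[C@@H]1CC[C@@H]2C[C@]1(CC2=C)CC(=O)OCc1ccccc1 | intermediate
14 | benzyl 2-[(1S,2R,5R)-2-formyl-6-oxobicyclo[3.2.1]octan-1-yl]acetate | O=C[C@@H]1CC[C@@H]2C[C@]1(CC2=O)CC(=O)OCc1ccccc1 | intermediate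
15 | prop-1-yn-1-ylmagnesium bromide | CC#C[Mg]Br | starting material
16 | methylmagnesium bromide | C[Mg]Br | starting material
17 | bromomagnesium alkoxide of benzyl 2-[(1S,2R,5R)-2-(1-hydroxybut-2-yn-1-yl)-6-oxobicyclo[3.2.1]octan-1-yl]acetate (not isolated) | CC#CC(O[Mg]Br)[C@@H]1CC[C@@H]2C[C@]1(CC2=O)CC(=O)OCc1ccccc1 | intermediate
18 | benzyl 2-[(1S,2R,5R,6S)-6-hydroxy-2-(1-hydroxybut-2-yn-1-yl)-6-methylbicyclo[3.2.1]octan-1-yl]acetate (both carbinol epimers) | CC#CC(O)[C@@H]1CC[C@@H]2C[C@]1(C[C@]2(C)O)CC(=O)OCc1ccccc1 | intermediate
19 | benzyl 2-[(1S,2R,5R,6S)-2-(but-2-ynoyl)-6-hydroxy-6-methylbicyclo[3.2.1]octan-1-yl]acetate | CC#CC(=O)[C@@H]1CC[C@@H]2C[C@]1(C[C@]2(C)O)CC(=O)OCc1ccccc1 | intermediate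
20 | benzyl 2-[(1S,2R,5R,6S)-6-hydroxy-2-[(2Z)-3-iodobut-2-enoyl]-6-methylbicyclo[3.2.1]octan-1-yl]acetate | I/C(C)=C\C(=O)[C@@H]1CC[C@@H]2C[C@]1(C[C@]2(C)O)CC(=O)OCc1ccccc1 | intermediate
21 | ethenylmagnesium bromide | C=C[Mg]Br | starting material
22 | benzyl 2-[(1S,2R,5R,6S)-6-hydroxy-2-[(3R,4Z)-3-hydroxy-5-iodohexa-1,4-dien-3-yl]-6-methylbicyclo[3.2.1]octan-1-yl]acetate | I/C(C)=C\[C@@](O)(C=C)[C@@H]1CC[C@@H]2C[C@]1(C[C@]2(C)O)CC(=O)OCc1ccccc1 | intermediate
23 | carbon monoxide | [C-]#[O+] | starting material
24 | benzyl 2-[(1S,2R,5R,6S)-2-[(2S)-2-ethenyl-4-methyl-5-oxo-2,5-dihydrofuran-2-yl]-6-hydroxy-6-methylbicyclo[3.2.1]octan-1-yl]acetate | CC1=C[C@](C=C)(OC1=O)[C@@H]1CC[C@@H]2C[C@]1(C[C@]2(C)O)CC(=O)OCc1ccccc1 | intermediate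
25 | acrolein | C=CC=O | starting material
26 | dilithium salt of 24 (C16 alkoxide, C6 ester enolate; not isolated) | CC1=C[C@](C=C)(OC1=O)[C@@H]1CC[C@@H]2C[C@]1(C[C@]2(C)O[Li])C=C(O[Li])OCc1ccccc1 | intermediate
27 | dilithium Michael adduct (C16 alkoxide, C4 lactone enolate, ring B closed; not isolated) | CC1=C(O[Li])O[C@]2(C=C)[C@@H]3CC[C@@H]4C[C@]3(C[C@]4(C)O[Li])[C@@H](C(=O)OCc3ccccc3)[C@H]12 | intermediate
28 | tetracyclic hydroxy lactone benzyl ester (10-vinyl, 4-[(1S)-1-hydroxyprop-2-en-1-yl]; 3S,4S,5R,6S,8R,9R,10R,13R,16S) | C[C@]1([C@@H](O)C=C)C(=O)O[C@]2(C=C)[C@@H]3CC[C@@H]4C[C@]3(C[C@]4(C)O)[C@@H](C(=O)OCc3ccccc3)[C@H]12 | intermediate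
29 | benzyl ester of the 1,2-didehydro target (3S,4S,5R,6S,8R,9R,10R,13R,16S) | C[C@@]12C(=O)O[C@]3(C=C[C@@H]1O)[C@@H]1CC[C@@H]4C[C@]1(C[C@]4(C)O)[C@@H](C(=O)OCc1ccccc1)[C@@H]32 | intermediate
30 | benzyl ester of the target (3S,4S,5R,6S,8R,9R,10R,13R,16S) | C[C@@]12C(=O)O[C@]3(CC[C@@H]1O)[C@@H]1CC[C@@H]4C[C@]1(C[C@]4(C)O)[C@@H](C(=O)OCc1ccccc1)[C@@H]32 | intermediate
31 | CNP0343121.3 (3,16-dihydroxy 19,10-lactone 7-acid; 3S,4S,5R,6S,8R,9R,10R,13R,16S) | C[C@@]12C(=O)O[C@]3(CC[C@@H]1O)[C@@H]1CC[C@@H]4C[C@]1(C[C@]4(C)O)[C@@H](C(=O)O)[C@@H]32 | target

## Step count and least certain steps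

Total step count: 18. Longest linear sequence: 18 steps (1 to 31); the other numbered starting materials each enter in a single step.

**Step 8 (key step).**
- What may go wrong: loss of the allylsilane by protodesilylation, or attack at the formyl carbon, before conjugate closure, because the allylsilane π bond must twist out of the plane of the forming five-membered ring. A second concern is unselective ketonisation at C9, or epimerisation of the aldehyde on handling.
- Fallback: the silicon-free enal 8 is cyclised by a Lewis-acid-promoted intramolecular ene reaction (Me2AlCl, CH2Cl2, −78 to 0 °C). The isopropenyl group adds through its CH2 terminus to C8 and a methyl hydrogen is handed to C9 on the same face. This forms the same C8–C15 bond and C16=C17 methylene, should place H9 cis to C15 by suprafacial delivery, and returns to the route at 13 with steps 6 and 7 omitted. No new compound is made on the way (F0).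

**Step 7.**
- What may go wrong: the silyl palladium species may engage the free enal (conjugate silylation or decarbonylation), or the doubly activated C6 methylene may attack the π-allyl intermediate, since the aldehyde is exposed at 80 °C.
- Fallback: mask the aldehyde first. From 9, trimethyl orthoformate with pyridinium tosylate in MeOH should give the dimethyl acetal of the chloride, F1. The same palladium and disilane conditions should then give the allylsilane acetal F2. Oxalic acid on wet silica gel in CH2Cl2, mild enough for the allylsilane, returns to the route at 11.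

**Step 10.**
- What may go wrong: poor facial selectivity of methyl addition at C16 if the endo face is less shielded than assumed, giving the 16-epimer.
- Fallback: put oxygen rather than carbon on the open face. From 13, addition of 15 alone (THF, −78 °C) gives the propargylic alcohol that retains the methylene, F3. Mukaiyama hydration (Mn(dpm)3, PhSiH3, O2, iPrOH) gives the C16 epimer complementary to the Grignard route and returns at 18.

**Step 13.**
- What may go wrong: poor or reversed facial selectivity at C10, because the Felkin–Anh preference of a ketone flanked by a quaternary carbon is a model prediction, or competing displacement of iodide.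
- Fallback: invert which group is on the ketone and which is the nucleophile, so the same intrinsic facial preference gives the other C10 epimer.
  - From 14, 21 (−78 °C) then 16 give the allylic alcohol diol F4.
  - Dess–Martin periodinane gives the vinyl ketone F5.
  - 15 (THF, −78 °C) gives the enynol F6.
  - [Cp*Ru(MeCN)3]PF6 (cat.) with BnMe2SiH gives the (Z)-vinylsilane F7 by trans-hydrosilylation, with silicon on the carbon remote from the hydroxyl.
  - N-iodosuccinimide replaces silicon by iodine with retention and returns at 22.

**Step 15.**
- What may go wrong: low simple diastereoselection in the aldol, since lactone enolates often discriminate aldehyde faces only moderately; the C3 epimer would be carried through the metathesis.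
- Fallback: correct C3 on the saturated compound. From 30 obtained as a mixture of C3 epimers, Dess–Martin periodinane gives the 3-ketone F8. K[HB(sBu)3] in THF at −78 °C should deliver hydride from the equatorial direction, as for other 4,4-disubstituted 3-ketones, giving the axial alcohol and returning at 30.

## Further compounds

F0 | step 8 | none | none
F1 | step 7 | benzyl 2-[(5R)-5-(3-chloroprop-1-en-2-yl)-2-(dimethoxymethyl)cyclohex-1-en-1-yl]acetate | COC(OC)C1=C(CC(=O)OCc2ccccc2)C[C@H](C(=C)CCl)CC1
F2 | step 7 | benzyl 2-[(5R)-2-(dimethoxymethyl)-5-[3-(trimethylsilyl)prop-1-en-2-yl]cyclohex-1-en-1-yl]acetate | COC(OC)C1=C(CC(=O)OCc2ccccc2)C[C@H](C(=C)C[Si](C)(C)C)CC1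
F3 | step 10 | benzyl 2-[(1S,2R,5R)-2-(1-hydroxybut-2-yn-1-yl)-6-methylidenebicyclo[3.2.1]octan-1-yl]acetate (both carbinol epimers) | CC#CC(O)[C@@H]1CC[C@@H]2C[C@]1(CC2=C)CC(=O)OCc1ccccc1
F4 | step 13 | benzyl 2-[(1S,2R,5R,6S)-6-hydroxy-2-(1-hydroxyprop-2-en-1-yl)-6-methylbicyclo[3.2.1]octan-1-yl]acetate (both carbinol epimers) | C=CC(O)[C@@H]1CC[C@@H]2C[C@]1(C[C@]2(C)O)CC(=O)OCc1ccccc1
F5 | step 13 | benzyl 2-[(1S,2R,5R,6S)-6-hydroxy-6-methyl-2-(prop-2-enoyl)bicyclo[3.2.1]octan-1-yl]acetate | C=CC(=O)[C@@H]1CC[C@@H]2C[C@]1(C[C@]2(C)O)CC(=O)OCc1ccccc1
F6 | step 13 | benzyl 2-[(1S,2R,5R,6S)-6-hydroxy-2-[(3R)-3-hydroxyhex-1-en-4-yn-3-yl]-6-methylbicyclo[3.2.1]octan-1-yl]acetate | CC#C[C@@](O)(C=C)[C@@H]1CC[C@@H]2C[C@]1(C[C@]2(C)O)CC(=O)OCc1ccccc1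
F7 | step 13 | benzyl 2-[(1S,2R,5R,6S)-2-[(3R,4Z)-5-[benzyl(dimethyl)silyl]-3-hydroxyhexa-1,4-dien-3-yl]-6-hydroxy-6-methylbicyclo[3.2.1]octan-1-yl]acetate | C[Si](C)(Cc1ccccc1)/C(C)=C\[C@@](O)(C=C)[C@@H]1CC[C@@H]2C[C@]1(C[C@]2(C)O)CC(=O)OCc1ccccc1
F8 | step 15 | benzyl ester of the 3-oxo analogue of the target (4S,5R,6S,8R,9R,10R,13R,16S) | C[C@@]12C(=O)O[C@]3(CCC1=O)[C@@H]1CC[C@@H]4C[C@]1(C[C@]4(C)O)[C@@H](C(=O)OCc1ccccc1)[C@@H]32
A1 | alternative 1 | 2-(3-oxobutyl)-2-(prop-2-yn-1-yl)cyclopentane-1,3-dione | CC(=O)CCC1(CC#C)C(=O)CCC1=O
A2 | alternative 1 | (7aR)-7a-(prop-2-yn-1-yl)-2,3,7,7a-tetrahydro-1H-indene-1,5(6H)-dione | O=C1CCC2=CC(=O)CC[C@]12CC#C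
A3 | alternative 2 | δ-lactone on C10 of the B/C/D tricycle with C5=C10 alkene, 3-hydroxyl, 16-hydroxyl and C7 silyl ether (C4 epimers) | CC1C(=O)O[C@@H](C[C@@H]1O)C2[C@@H]3CC[C@@H]4C[C@]3(C[C@]4(C)O)[C@@H](CO[Si](C)(C)C(C)(C)C)C=2
A4 | alternative 2 | ring A cyclohexene 19-oic acid with 3-hydroxyl and C1=C10 alkene | C[C@@]1(C(=O)O)[C@@H](O)CC=C2[C@@H]3CC[C@@H]4C[C@]3(C[C@]4(C)O)[C@@H](CO[Si](C)(C)C(C)(C)C)[C@H]12
A5 | alternative 3 | butenolide with 3-oxopropyl chain on C10, C6 dimethyl malonate and 16-triethylsilyl ether | CC1=C[C@](CCC=O)(OC1=O)[C@@H]1CC[C@@H]2C[C@]1(C[C@]2(C)O[Si](CC)(CC)CC)C(C(=O)OC)C(=O)OC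
A6 | alternative 3 | pentacyclic lactone with C6 geminal diester and 3-hydroxyl | C[C@@]12C(=O)O[C@]3(CC[C@@H]1O)[C@@H]1CC[C@@H]4C[C@]1(C[C@]4(C)O[Si](CC)(CC)CC)C(C(=O)OC)(C(=O)OC)[C@@H]32
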